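The α-methylene-γ-butyrolactone (ring O–C6–C7–C11–C12) is disconnected at O–C6 and C7–C11, so the complete lactone derives from 2-bromoacrylic acid and the C6=C7 bond of a ten-membered cyclodeca-1,3,7-triene. One palladium-catalysed diene heteroannulation should form both bonds, set C6 and C7 and leave C4=C5 in place; it exploits the fact that O–C6 is allylic to C4=C5, i.e. the lactone is a carboxylate-trapped C4–C5–C6 allylpalladium. The precursor is the all-ring-cis macrocyclic triene carrying the C8 carbinol in the epimeric configuration (inverted afterwards by Mitsunobu esterification with isovaleric acid); it is closed by ring-closing metathesis of a tetraene assembled by two Horner–Wadsworth–Emmons olefinations.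

Key step: step 13

Numbering used below (germacranolide numbering of the target): carbocycle C1–C10; lactone O on C6, C7–C11–C12(=O); exo-methylene C13; formyl carbon C14 on C10; hydroxymethyl carbon C15 on C4.
Remark: the two trisubstituted ring double bonds (C1=C10, C4=C5) are E by the CIP rules but hold their two ring carbons cis; the route builds and keeps this geometry.

Step 1
Reactants: 1 triethyl phosphonoacetate; 2 3-bromo-1,1-dimethoxypropane
Product: 3 ethyl 2-(diethoxyphosphoryl)-5,5-dimethoxypentanoate
Conditions: NaH, DMSO, rt → 60 °C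
Reagents that add atoms: none
Why: SN2 C-alkylation of the sodium phosphonoacetate by a primary bromide should give the mono-alkylated phosphonate, whose new stereocentre is lost in step 2.

Step 2
Reactants: 3 ethyl 2-(diethoxyphosphoryl)-5,5-dimethoxypentanoate; 4 acrolein
Product: 5 ethyl (2E)-2-(3,3-dimethoxypropyl)penta-2,4-dienoate
Conditions: NaH, THF, 0 °C; then 4, −20 °C → rt
Reagents that add atoms: none
Why: Horner–Wadsworth–Emmons olefination of an α-substituted phosphonoacetate should give mainly the E enoate (ester trans to the vinyl group), which fixes the later ring-cis C4=C5 geometry.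

Step 3
Reactants: 5 ethyl (2E)-2-(3,3-dimethoxypropyl)penta-2,4-dienoate
Product: 6 (2E)-2-(3,3-dimethoxypropyl)penta-2,4-dien-1-ol
Conditions: i-Bu2AlH (2.5 equiv), CH2Cl2, −78 °C; aq. potassium sodium tartrate (KNaC4H4O6)
Reagents that add atoms: none
Why: 1,2-reduction of the conjugated ester by the aluminium hydride should give the allylic alcohol (C15–OH) without touching the acetal or the diene.

Step 4
Reactants: 6 (2E)-2-(3,3-dimethoxypropyl)penta-2,4-dien-1-ol
Product: 7 tert-butyl{[(2E)-2-(3,3-dimethoxypropyl)penta-2,4-dien-1-yl]oxy}diphenylsilane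
Conditions: t-BuPh2SiCl, imidazole, CH2Cl2, rt
Reagents that add atoms: tert-butyl(chloro)diphenylsilane, CC(C)(C)[Si](Cl)(c1ccccc1)c1ccccc1
Why: Standard silylation of a primary alcohol; the acid-stable silyl ether is chosen so that it survives step 5.

Step 5
Reactants: 7 tert-butyl{[(2E)-2-(3,3-dimethoxypropyl)penta-2,4-dien-1-yl]oxy}diphenylsilane
Product: 8 (4E)-4-{[(tert-butyldiphenylsilyl)oxy]methyl}hepta-4,6-dienal
Conditions: PPTS (cat.), acetone/H2O, 50 °C
Reagents that add atoms: water, O
Why: Mild acid-catalysed hydrolysis of the dimethyl acetal should free the C1 aldehyde while the silyl ether and the diene persist.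

Step 6
Reactants: 9 (5S)-5-(hydroxymethyl)oxolan-2-one
Product: 10 (2S)-5-oxooxolane-2-carbaldehyde
Conditions: Dess–Martin periodinane, CH2Cl2, rt
Reagents that add atoms: none
Why: Neutral Dess–Martin oxidation should give the α-oxygenated aldehyde without epimerising the stereocentre that becomes C8.

Step 7
Reactants: 10 (2S)-5-oxooxolane-2-carbaldehyde
Product: 11 (5S)-5-ethenyloxolan-2-one
Conditions: Ph3PCH3Br, KN(SiMe3)2, THF, −78 → 0 °C
Reagents that add atoms: methyltriphenylphosphonium bromide, C[P+](c1ccccc1)(c1ccccc1)c1ccccc1.[Br-]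
Why: Wittig methylenation with the salt-free ylide at low temperature should react at the aldehyde much faster than at the lactone and faster than enolisation, so the stereocentre is kept.

Step 8
Reactants: 11 (5S)-5-ethenyloxolan-2-one
Product: 13 diethyl [(5S)-5-ethenyl-2-oxooxolan-3-yl]phosphonate, via enol phosphate 12 (not isolated)
Conditions: LiN(i-Pr)2 (2.3 equiv), ClP(O)(OEt)2, THF, −78 °C → rt; 1 M HCl
Reagents that add atoms: diethyl chlorophosphate, CCOP(=O)(Cl)OCC
Why: O-phosphorylation of the lactone enolate gives 12, which the second equivalent of amide base should convert by 1,3-phosphorus migration (phosphate–phosphonate rearrangement) into the C-phosphonate; C5 is not involved and the new C3 centre is inconsequential.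

Step 9
Reactants: 13 diethyl [(5S)-5-ethenyl-2-oxooxolan-3-yl]phosphonate; 8 (4E)-4-{[(tert-butyldiphenylsilyl)oxy]methyl}hepta-4,6-dienal
Product: 14 (3E,5S)-3-[(4E)-4-{[(tert-butyldiphenylsilyl)oxy]methyl}hepta-4,6-dien-1-ylidene]-5-ethenyloxolan-2-one
Conditions: NaH, THF, 0 °C; then 8, 0 °C → rt
Reagents that add atoms: none
Why: Horner–Wadsworth–Emmons olefination of the α-phosphono lactone should give mainly the E alkylidene lactone (C2 trans to the carbonyl C14, cis to C9), i.e. the ring-cis C1=C10 geometry, with the minor Z isomer removed by chromatography.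

Step 10
Reactants: 14 (3E,5S)-3-[(4E)-4-{[(tert-butyldiphenylsilyl)oxy]methyl}hepta-4,6-dien-1-ylidene]-5-ethenyloxolan-2-one
Product: 15 (3S,5E,9E)-9-{[(tert-butyldiphenylsilyl)oxy]methyl}-5-(hydroxymethyl)dodeca-1,5,9,11-tetraen-3-ol
Conditions: i-Bu2AlH (4 equiv), CH2Cl2, −78 → 0 °C; aq. potassium sodium tartrate (KNaC4H4O6)
Reagents that add atoms: none
Why: Exhaustive 1,2-reduction of the α-alkylidene lactone through the lactol should give the C14/C8 diol with the stereocentre and both trisubstituted alkenes unchanged.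

Step 11
Reactants: 15 (3S,5E,9E)-9-{[(tert-butyldiphenylsilyl)oxy]methyl}-5-(hydroxymethyl)dodeca-1,5,9,11-tetraen-3-ol
Product: 16 (3S,5E,9E)-9-{[(tert-butyldiphenylsilyl)oxy]methyl}-5-{[(triethylsilyl)oxy]methyl}dodeca-1,5,9,11-tetraen-3-ol
Conditions: Et3SiCl (1.05 equiv), imidazole, CH2Cl2, −78 °C
Reagents that add atoms: chlorotriethylsilane, CC[Si](Cl)(CC)CC
Why: Kinetic silylation should take the primary allylic C14 hydroxyl and leave the secondary C8 carbinol free.

Step 12
Reactants: 16 (3S,5E,9E)-9-{[(tert-butyldiphenylsilyl)oxy]methyl}-5-{[(triethylsilyl)oxy]methyl}dodeca-1,5,9,11-tetraen-3-ol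
Product: 17 (1S,2Z,4E,8E)-5-{[(tert-butyldiphenylsilyl)oxy]methyl}-9-{[(triethylsilyl)oxy]methyl}cyclodeca-2,4,8-trien-1-ol (all three ring double bonds cis within the ring; C1 of this name is C8)
Conditions: second-generation Grubbs catalyst RuCl2(=CHPh)(PCy3)(H2IMes) (10 mol %), 1,4-benzoquinone (20 mol %), CH2Cl2 (1 mM), 40 °C
Reagents that add atoms: none
Why: Diene–ene ring-closing metathesis between the vinyl carbinol and the terminal diene double bond should close the ten-membered ring, which can hold the new C6=C7 bond only as the Z isomer, while the two trisubstituted alkenes are inert and loss of ethene drives the closure.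

Step 13
Reactants: 17 (1S,2Z,4E,8E)-5-{[(tert-butyldiphenylsilyl)oxy]methyl}-9-{[(triethylsilyl)oxy]methyl}cyclodeca-2,4,8-trien-1-ol; 18 2-bromoacrylic acid
Product: 20 (6R,7R,8S)-15-(tert-butyldiphenylsilyloxy)-8-hydroxy-14-(triethylsilyloxy)germacra-1(10),4,11(13)-trien-12,6-olide, via allylpalladium carboxylate 19 (not isolated)
Conditions: Pd(OAc)2 (10 mol %), PPh3 (25 mol %), Ag2CO3 (1 equiv), DMF, 60 °C, slow addition of 18 (1.5 equiv)
Reagents that add atoms: none
Why: Oxidative addition of zerovalent palladium to the C–Br bond of 18 gives a 1-carboxyvinyl complex of divalent palladium, whose syn-carbopalladation of the ring diene at its less substituted terminus C7 forms C11–C7 and leaves the allyl complex 19 over C6–C5–C4; the tethered carboxylate then attacks the allyl terminus C6 (O–C6, a 5-exo closure onto the allyl and the only ring closed) and releases zerovalent palladium. The closest known reaction type is the Larock heteroannulation of 1,3-dienes with aryl or vinylic halides that carry a carboxylic acid. C7 is controlled by the C8 carbinol: in the tub-shaped ring the hydroxyl sits pseudo-equatorially on the periphery and the inner diene face is shielded by the C1=C10 unit, so peripheral, hydroxyl-assisted delivery should place C11 trans to O8, as medium-ring cis-cycloalkenols generally react. C6 is controlled by the mode of C–O bond formation: with bromide removed by silver, the bis(triphenylphosphine) allyl cation cannot bind the carboxylate, which therefore attacks anti to palladium, and syn-insertion into the (Z)-C6=C7 bond followed by anti attack amounts to anti-carbo-oxygenation, i.e. the trans-fused lactone. Regioselectivity (C7 over the fully substituted C4 in the insertion; C6 over the tertiary C4 in the closure, which would need a seven-membered ring), chemoselectivity (conjugated diene over the trisubstituted C1=C10) and the ring-cis geometry of the surviving C4=C5 bond (C3 is held anti on the allyl by the ring) should all follow from the cyclic substrate.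

Step 14
Reactants: 20 (6R,7R,8S)-15-(tert-butyldiphenylsilyloxy)-8-hydroxy-14-(triethylsilyloxy)germacra-1(10),4,11(13)-trien-12,6-olide; 21 isovaleric acid (3-methylbutanoic acid)
Product: 22 (6R,7R,8R)-15-(tert-butyldiphenylsilyloxy)-8-(3-methylbutanoyloxy)-14-(triethylsilyloxy)germacra-1(10),4,11(13)-trien-12,6-olide
Conditions: PPh3, DIAD, toluene, 0 °C → rt (betaine pre-formed)
Reagents that add atoms: none
Why: Mitsunobu esterification should displace the C8 oxyphosphonium ion by isovalerate with clean SN2 inversion, turning the (8S) carbinol into the (8R) ester of the target.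

Step 15
Reactants: 22 (6R,7R,8R)-15-(tert-butyldiphenylsilyloxy)-8-(3-methylbutanoyloxy)-14-(triethylsilyloxy)germacra-1(10),4,11(13)-trien-12,6-olide
Product: 23 (6R,7R,8R)-15-(tert-butyldiphenylsilyloxy)-8-(3-methylbutanoyloxy)-14-oxogermacra-1(10),4,11(13)-trien-12,6-olide
Conditions: (COCl)2, DMSO, CH2Cl2, −78 → −30 °C; then Et3N, → 0 °C
Reagents that add atoms: none
Why: Under Swern conditions a primary triethylsilyl ether is converted directly into the aldehyde (the chlorosulfonium ion exchanges the silyl group), whereas the tert-butyldiphenylsilyl ether, the ester and the lactone should be untouched.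

Step 16
Reactants: 23 (6R,7R,8R)-15-(tert-butyldiphenylsilyloxy)-8-(3-methylbutanoyloxy)-14-oxogermacra-1(10),4,11(13)-trien-12,6-olide
Product: 24 (6R,7R,8R)-15-hydroxy-8-(3-methylbutanoyloxy)-14-oxogermacra-1(10),4,11(13)-trien-12,6-olide (CNP0345200.3)
Conditions: HF·pyridine, pyridine/THF, 0 °C → rt
Reagents that add atoms: none
Why: Buffered fluoride cleavage of the primary silyl ether should free the C15 alcohol without affecting the α-methylene lactone, the enal or the isovalerate.

Compound list
1 | triethyl phosphonoacetate | CCOC(=O)CP(=O)(OCC)OCC | starting material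
2 | 3-bromo-1,1-dimethoxypropane | COC(CCBr)OC | starting material
3 | ethyl 2-(diethoxyphosphoryl)-5,5-dimethoxypentanoate (racemic) | CCOC(=O)C(CCC(OC)OC)P(=O)(OCC)OCC | intermediate
4 | acrolein | C=CC=O | starting material
5 | ethyl (2E)-2-(3,3-dimethoxypropyl)penta-2,4-dienoate | CCOC(=O)/C(CCC(OC)OC)=C/C=C | intermediate
6 | (2E)-2-(3,3-dimethoxypropyl)penta-2,4-dien-1-ol | OC/C(CCC(OC)OC)=C/C=C | intermediate
7 | tert-butyl{[(2E)-2-(3,3-dimethoxypropyl)penta-2,4-dien-1-yl]oxy}diphenylsilane | CC(C)(C)[Si](c1ccccc1)(c1ccccc1)OC/C(CCC(OC)OC)=C/C=C | intermediate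
8 | (4E)-4-{[(tert-butyldiphenylsilyl)oxy]methyl}hepta-4,6-dienal | CC(C)(C)[Si](c1ccccc1)(c1ccccc1)OC/C(CCC=O)=C/C=C | intermediate
9 | (5S)-5-(hydroxymethyl)oxolan-2-one | OC[C@@H]1CCC(=O)O1 | starting material
10 | (2S)-5-oxooxolane-2-carbaldehyde | O=C[C@@H]1CCC(=O)O1 | intermediate
11 | (5S)-5-ethenyloxolan-2-one | C=C[C@@H]1CCC(=O)O1 | intermediate
12 | diethyl (5S)-5-ethenyl-4,5-dihydrofuran-2-yl phosphate (enol phosphate) | C=C[C@@H]1CC=C(OP(=O)(OCC)OCC)O1 | intermediate
13 | diethyl [(5S)-5-ethenyl-2-oxooxolan-3-yl]phosphonate (C3 epimers) | C=C[C@@H]1CC(P(=O)(OCC)OCC)C(=O)O1 | intermediate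
14 | (3E,5S)-3-[(4E)-4-{[(tert-butyldiphenylsilyl)oxy]methyl}hepta-4,6-dien-1-ylidene]-5-ethenyloxolan-2-one | C=C[C@@H]1C/C(=C\CC/C(CO[Si](c2ccccc2)(c2ccccc2)C(C)(C)C)=C\C=C)C(=O)O1 | intermediate
15 | (3S,5E,9E)-9-{[(tert-butyldiphenylsilyl)oxy]methyl}-5-(hydroxymethyl)dodeca-1,5,9,11-tetraen-3-ol | C=C[C@@H](O)C/C(CO)=C\CC/C(CO[Si](c1ccccc1)(c1ccccc1)C(C)(C)C)=C\C=C | intermediate
16 | (3S,5E,9E)-9-{[(tert-butyldiphenylsilyl)oxy]methyl}-5-{[(triethylsilyl)oxy]methyl}dodeca-1,5,9,11-tetraen-3-ol | C=C[C@@H](O)C/C(CO[Si](CC)(CC)CC)=C\CC/C(CO[Si](c1ccccc1)(c1ccccc1)C(C)(C)C)=C\C=C | intermediate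
17 | (1S,2Z,4E,8E)-5-{[(tert-butyldiphenylsilyl)oxy]methyl}-9-{[(triethylsilyl)oxy]methyl}cyclodeca-2,4,8-trien-1-ol | C1/C(CO[Si](c2ccccc2)(c2ccccc2)C(C)(C)C)=C\C=C/[C@@H](O)C/C(CO[Si](CC)(CC)CC)=C\C1 | intermediate
18 | 2-bromoacrylic acid | C=C(Br)C(=O)O | starting material
19 | allylpalladium carboxylate: bis(triphenylphosphine)palladium (divalent) on C6–C5–C4 of the C7-vinylated ring, carboxylate as counter-ion, drawn in its C6-bound form | C=C(C(=O)[O-])[C@@H]1[C@@H](O)C/C(CO[Si](CC)(CC)CC)=C\CC/C(CO[Si](c2ccccc2)(c2ccccc2)C(C)(C)C)=C\[C@@H]1[Pd-]([P+](c1ccccc1)(c1ccccc1)c1ccccc1)[P+](c1ccccc1)(c1ccccc1)c1ccccc1 | intermediate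
20 | (6R,7R,8S)-15-(tert-butyldiphenylsilyloxy)-8-hydroxy-14-(triethylsilyloxy)germacra-1(10),4,11(13)-trien-12,6-olide (trans-fused lactone, 8-OH trans to C11) | C=C1C(=O)O[C@@H]2/C=C(/CO[Si](c3ccccc3)(c3ccccc3)C(C)(C)C)CC/C=C(/CO[Si](CC)(CC)CC)C[C@H](O)[C@@H]12 | intermediate
21 | isovaleric acid (3-methylbutanoic acid) | CC(C)CC(=O)O | starting material
22 | (6R,7R,8R)-15-(tert-butyldiphenylsilyloxy)-8-(3-methylbutanoyloxy)-14-(triethylsilyloxy)germacra-1(10),4,11(13)-trien-12,6-olide | C=C1C(=O)O[C@@H]2/C=C(/CO[Si](c3ccccc3)(c3ccccc3)C(C)(C)C)CC/C=C(/CO[Si](CC)(CC)CC)C[C@@H](OC(=O)CC(C)C)[C@@H]12 | intermediate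
23 | (6R,7R,8R)-15-(tert-butyldiphenylsilyloxy)-8-(3-methylbutanoyloxy)-14-oxogermacra-1(10),4,11(13)-trien-12,6-olide | C=C1C(=O)O[C@@H]2/C=C(/CO[Si](c3ccccc3)(c3ccccc3)C(C)(C)C)CC/C=C(/C=O)C[C@@H](OC(=O)CC(C)C)[C@@H]12 | intermediate
24 | (6R,7R,8R)-15-hydroxy-8-(3-methylbutanoyloxy)-14-oxogermacra-1(10),4,11(13)-trien-12,6-olide (CNP0345200.3) | C=C1C(=O)O[C@@H]2/C=C(/CO)CC/C=C(/C=O)C[C@@H](OC(=O)CC(C)C)[C@@H]12 | target

Total step count: 16. Longest linear sequence: 13 steps (steps 1–5, then 9–16); the lactone arm (steps 6–8) joins at step 9.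

Steps most likely to fail

1. Step 13 (key step). The carbopalladation may show low or reversed facial selectivity with respect to the C8 carbinol (delivery of C11 cis to O8). Closure of the C6–O bond from the palladium-bearing face would in addition erode the trans ring fusion. Fallback, setting out from 17 and returning at 22: 17 is esterified with 21 under the Mitsunobu conditions of step 14, which inverts C8 and gives (1R,2Z,4E,8E)-5-{[(tert-butyldiphenylsilyl)oxy]methyl}-9-{[(triethylsilyl)oxy]methyl}cyclodeca-2,4,8-trien-1-yl 3-methylbutanoate F1. F1 is then annulated with 18 under phosphine-free, chloride-rich conditions (Pd(OAc)2, n-Bu4NCl, NaHCO3, DMF, 60 °C), which should not ionise the allylic ester and still favour external carboxylate attack. Delivery of C11 cis to the C8 oxygen then gives 22 directly, so the final C8 configuration is set before the annulation and step 14 is no longer needed.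

2. Step 12. Intermolecular metathesis (oligomerisation) may outrun closure of the strained ten-membered ring, and loading of the catalyst on the diene terminus may lead to truncated rings. Fallback, setting out from 14 and returning at 17: the ring is closed before the reduction, on the lactone 14, whose butyrolactone holds the C8 vinyl group and the E-alkylidene chain close together as a temporary conformational lock. Ring-closing metathesis with the same ruthenium catalyst should give the bridged bicyclic lactone (8S)-15-(tert-butyldiphenylsilyloxy)cyclodeca-1(10),4,6-triene-14,8-carbolactone F2. Reduction with i-Bu2AlH as in step 10 opens it to the cyclic diol (1S,2Z,4E,8E)-5-{[(tert-butyldiphenylsilyl)oxy]methyl}-9-(hydroxymethyl)cyclodeca-2,4,8-trien-1-ol F3, and selective silylation with Et3SiCl as in step 11 gives 17.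

3. Step 14. The hindered C8 oxyphosphonium ion, flanked by the branched C7, may eliminate or react incompletely instead of undergoing clean inversion. Fallback, setting out from 20 and returning at 22: Dess–Martin oxidation of 20 gives the 8-oxo lactone F4 (the 8-ketone of 20). Luche reduction (NaBH4, CeCl3, MeOH, −78 °C) should deliver hydride from the ring periphery, trans to C11, and give the (6R,7R,8R)-8-hydroxy lactone F5. Acylation of F5 with isovaleric anhydride, DMAP and Et3N in CH2Cl2 (retention) gives 22.

Further compounds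
F1 | step 13 | (1R,2Z,4E,8E)-5-{[(tert-butyldiphenylsilyl)oxy]methyl}-9-{[(triethylsilyl)oxy]methyl}cyclodeca-2,4,8-trien-1-yl 3-methylbutanoate | C1/C(CO[Si](c2ccccc2)(c2ccccc2)C(C)(C)C)=C\C=C/[C@H](OC(=O)CC(C)C)C/C(CO[Si](CC)(CC)CC)=C\C1
F2 | step 12 | bridged bicyclic lactone: (8S)-15-(tert-butyldiphenylsilyloxy)cyclodeca-1(10),4,6-triene-14,8-carbolactone | C1/C(CO[Si](c2ccccc2)(c2ccccc2)C(C)(C)C)=C\C=C/[C@@H]2C/C(C(=O)O2)=C\C1
F3 | step 12 | (1S,2Z,4E,8E)-5-{[(tert-butyldiphenylsilyl)oxy]methyl}-9-(hydroxymethyl)cyclodeca-2,4,8-trien-1-ol | C1/C(CO[Si](c2ccccc2)(c2ccccc2)C(C)(C)C)=C\C=C/[C@@H](O)C/C(CO)=C\C1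
F4 | step 14 | 8-oxo derivative of 20: 15-(tert-butyldiphenylsilyloxy)-8-oxo-14-(triethylsilyloxy)germacra-1(10),4,11(13)-trien-12,6-olide | C=C1C(=O)O[C@@H]2/C=C(/CO[Si](c3ccccc3)(c3ccccc3)C(C)(C)C)CC/C=C(/CO[Si](CC)(CC)CC)CC(=O)[C@@H]12
F5 | step 14 | (6R,7R,8R)-15-(tert-butyldiphenylsilyloxy)-8-hydroxy-14-(triethylsilyloxy)germacra-1(10),4,11(13)-trien-12,6-olide | C=C1C(=O)O[C@@H]2/C=C(/CO[Si](c3ccccc3)(c3ccccc3)C(C)(C)C)CC/C=C(/CO[Si](CC)(CC)CC)C[C@@H](O)[C@@H]12
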